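**Plan**
- **Cuts, in retrosynthetic order:** the nine O–benzyl bonds; the C3–H and C4–H bonds, leading back to a flav-3-ene; the C3=C4 bond of pyran ring C (ring-closing metathesis); the C3–O bond of the 3-gallate (acid plus terminal alkyne); the O1–C2 ether bond (phenol plus propargylic ester); the 5-O-gallate ester bond.
- **Enabling feature:** in ring C, C3 carries an acyloxy group and its neighbour C4 is a CH2 bonded to C4a of ring A. C3–C4 can therefore be carried as the C=C of a cyclic enol gallate conjugated with ring A. C2, the only sp3 carbon left in that ring, holds the B-ring aryl group over one alkene face.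
- **Forward:** ring A (from 2,4,6-trihydroxybenzaldehyde) becomes a 2-vinylphenol monogallate, and ring B (from catalogue 3,4-bis(benzyloxy)benzaldehyde) becomes a propargylic acetate. The two are joined at O1–C2, the second gallate is added across the alkyne, and ring C, the only ring made, closes last.
- **Stereochemistry:** C2 (R) comes from a ligand-controlled copper-catalysed propargylic etherification. C3 (R) comes from syn addition of H2 to the enol gallate on the face away from the C2 aryl group. This gives the 2,3-cis relation that oxygen delivery to a flav-3-ene would not give.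

Key step: step 7

Assumption: the (R,R)-pybox ligand is taken to give the (S)-configured propargylic aryl ether. The sense of induction must be checked on the first batch, and the equally available (S,S)-ligand is used if it proves opposite.

Step 1
Reactants: 1 2,4,6-trihydroxybenzaldehyde
Product: 2 4-(benzyloxy)-2,6-dihydroxybenzaldehyde
Conditions: BnBr (1.0 equiv), NaHCO3, MeCN, 70 °C
Reagents that add atoms: benzyl bromide, BrCc1ccccc1
Why: Williamson etherification with a weak base, in which the 4-OH is the most acidic hydroxyl and the only one not hydrogen-bonded to the formyl group, so one equivalent of benzyl bromide should stop at the 4-O-benzyl ether as in the regioselective 4-O-benzylation of 2,4-dihydroxybenzaldehyde.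

Step 2
Reactants: 2 4-(benzyloxy)-2,6-dihydroxybenzaldehyde
Product: 3 5-(benzyloxy)-2-vinylbenzene-1,3-diol
Conditions: MePPh3Br (4.0 equiv), KOtBu (3.8 equiv), THF, 0 °C to rt; aq NH4Cl, BHT
Reagents that add atoms: methyltriphenylphosphonium bromide, C[P+](c1ccccc1)(c1ccccc1)c1ccccc1.[Br-]
Why: Wittig methylenation as practised on salicylaldehydes, in which part of the ylide serves as base for the two phenols and the excess olefinates the formyl group, while a buffered work-up with BHT protects the electron-rich vinylresorcinol from acid-induced oligomerisation.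

Step 3
Reactants: 3 5-(benzyloxy)-2-vinylbenzene-1,3-diol; 4 3,4,5-tris(benzyloxy)benzoic acid
Product: 5 5-(benzyloxy)-3-hydroxy-2-vinylphenyl 3,4,5-tris(benzyloxy)benzoate
Conditions: 4 (0.9 equiv), DCC, DMAP (cat.), CH2Cl2, 0 °C to rt
Reagents that add atoms: none
Why: Steglich esterification of a symmetric diol whose two hydroxyls are equivalent, so only the degree of acylation needs control (acid as limiting reagent, diol and diester separated and recycled), and the acyloxy group also lowers the carbon nucleophilicity of ring A for step 5.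

Step 4
Reactants: 6 3,4-bis(benzyloxy)benzaldehyde; 7 ethynylmagnesium bromide
Product: 9 rac-1-[3,4-bis(benzyloxy)phenyl]prop-2-yn-1-yl acetate, via bromomagnesium alkoxide 8 (not isolated)
Conditions: THF, 0 °C; then Ac2O, 0 °C to rt
Reagents that add atoms: acetic anhydride, CC(=O)OC(C)=O
Why: Grignard 1,2-addition to the aldehyde followed by O-acylation of the magnesium alkoxide in the same flask gives the propargylic acetate, and its racemic stereocentre is of no consequence because it is erased in step 5.

Step 5
Reactants: 5 5-(benzyloxy)-3-hydroxy-2-vinylphenyl 3,4,5-tris(benzyloxy)benzoate; 9 rac-1-[3,4-bis(benzyloxy)phenyl]prop-2-yn-1-yl acetate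
Product: 10 5-(benzyloxy)-3-{[(1S)-1-[3,4-bis(benzyloxy)phenyl]prop-2-yn-1-yl]oxy}-2-vinylphenyl 3,4,5-tris(benzyloxy)benzoate
Conditions: CuOTf·½C6H6 (5 mol %), (R,R)-Ph-pybox (6 mol %), iPr2NEt (1.2 equiv), ClCH2CH2Cl, −10 °C
Reagents that add atoms: none
Why: Copper-catalysed enantioselective propargylic etherification with a phenol, in which the copper acetylide of 9 loses acetate to a planar copper allenylidene so that both enantiomers converge, and the pybox ligand decides the face on which the phenol oxygen of 5 attacks, setting the future C2 (S here, R after step 6 by a change of CIP priorities only).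

Step 6
Reactants: 10 (S)-propargylic aryl ether; 4 3,4,5-tris(benzyloxy)benzoic acid
Product: 11 (3R)-3-[3,4-bis(benzyloxy)phenyl]-3-[5-(benzyloxy)-3-{[3,4,5-tris(benzyloxy)benzoyl]oxy}-2-vinylphenoxy]prop-1-en-2-yl 3,4,5-tris(benzyloxy)benzoate
Conditions: [RuCl2(p-cymene)]2 (2 mol %), P(2-furyl)3 (4 mol %), Na2CO3 (4 mol %), toluene, 50 °C
Reagents that add atoms: none
Why: Ruthenium(II)-catalysed Markovnikov hydroacyloxylation of a terminal alkyne, in which carboxylate attacks the internal carbon of the Ru-bound alkyne (the regiochemistry also seen with O-substituted propargylic substrates), and the nearly neutral medium leaves the styrene, the aryl ester and C2 untouched.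

Step 7
Reactants: 11 enol gallate diene
Product: 12 (2R)-7-(benzyloxy)-2-[3,4-bis(benzyloxy)phenyl]-2H-chromene-3,5-diyl bis[3,4,5-tris(benzyloxy)benzoate] (nona-O-benzyl 3,5-bis(galloyloxy)flav-3-ene)
Conditions: Hoveyda–Grubbs II (10 mol %, two portions), 1,4-benzoquinone (20 mol %), toluene (2 mM), 80 °C, Ar sparge
Reagents that add atoms: none
Why: Ring-closing olefin metathesis: the catalyst first exchanges its benzylidene for the monosubstituted styrene terminus of 11 (the 1,1-disubstituted enol ester alkene is too hindered to initiate), the resulting aryl alkylidene, stabilised by O1 like an isopropoxybenzylidene chelate, undergoes [2+2] cycloaddition with the tethered CH2=C(OCOAr) unit with Ru at the CH2 end, and cycloreversion releases 12 and Ru=CH2, which re-enters the cycle at the next styrene with loss of ethene. The closest known reactions are the RCM of 2-vinylaryl allyl ethers to 2H-chromenes and the RCM of 1,1-disubstituted enol ethers, silyl enol ethers and enol esters to heteroatom-substituted cycloalkenes with second-generation ruthenium catalysts. Ring C (O1, C2, C3, C4, C4a, C8a) closes as a six-membered ring by formation of the C3=C4 bond, both alkene carbons becoming endocyclic. No stereocentre is formed, and C2 is a spectator because the medium is neutral and benzoquinone intercepts ruthenium hydrides that could move the double bond towards C2. The step needs ring closure to win over styrene homodimerisation and must avoid an acyloxy-substituted (Fischer-type) carbene: the short O1–C2 tether, high dilution and ethene removal secure the first, and the tether geometry, which lets the alkylidene carbon bond only to C3, secures the second.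

Step 8
Reactants: 12 nona-O-benzyl 3,5-bis(galloyloxy)flav-3-ene
Product: 13 (2R,3R)-7-(benzyloxy)-2-[3,4-bis(benzyloxy)phenyl]-3,4-dihydro-2H-chromene-3,5-diyl bis[3,4,5-tris(benzyloxy)benzoate] (nona-O-benzyl-(−)-epicatechin 3,5-di-O-gallate)
Conditions: H2 (1–4 atm), 5% Rh/Al2O3, EtOAc–THF, rt
Reagents that add atoms: none
Why: Heterogeneous syn hydrogenation of a cyclic enol ester, in which A(1,2) strain with the C3 gallate pushes the C2 aryl group pseudo-axial over one face so that both hydrogens arrive on the face of C2–H and C3 becomes R (2,3-cis), rhodium on alumina being chosen because it saturates alkenes with little hydrogenolysis of benzylic, allylic or vinylic C–O bonds.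

Step 9
Reactants: 13 nona-O-benzyl-(−)-epicatechin 3,5-di-O-gallate
Product: 14 (−)-epicatechin 3,5-di-O-gallate
Conditions: H2 (1 atm), 20% Pd(OH)2/C, THF–MeOH, rt
Reagents that add atoms: none
Why: Catalytic hydrogenolysis of the nine aryl benzyl ethers under neutral conditions, the usual last step for perbenzylated flavan-3-ol gallates, which should leave both esters, the O1–C2 bond and both stereocentres unchanged.

**Compound list**
1 | 2,4,6-trihydroxybenzaldehyde | O=Cc1c(O)cc(O)cc1O | starting material
2 | 4-(benzyloxy)-2,6-dihydroxybenzaldehyde | O=Cc1c(O)cc(OCc2ccccc2)cc1O | intermediate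
3 | 5-(benzyloxy)-2-vinylbenzene-1,3-diol | C=Cc1c(O)cc(OCc2ccccc2)cc1O | intermediate
4 | 3,4,5-tris(benzyloxy)benzoic acid | O=C(O)c1cc(OCc2ccccc2)c(OCc2ccccc2)c(OCc2ccccc2)c1 | starting material
5 | 5-(benzyloxy)-3-hydroxy-2-vinylphenyl 3,4,5-tris(benzyloxy)benzoate | C=Cc1c(O)cc(OCc2ccccc2)cc1OC(=O)c1cc(OCc2ccccc2)c(OCc2ccccc2)c(OCc2ccccc2)c1 | intermediate
6 | 3,4-bis(benzyloxy)benzaldehyde | O=Cc1ccc(OCc2ccccc2)c(OCc2ccccc2)c1 | starting material
7 | ethynylmagnesium bromide | C#C[Mg]Br | starting material
8 | bromomagnesium 1-[3,4-bis(benzyloxy)phenyl]prop-2-yn-1-olate (racemic, not isolated) | C#CC(O[Mg]Br)c1ccc(OCc2ccccc2)c(OCc2ccccc2)c1 | intermediate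
9 | rac-1-[3,4-bis(benzyloxy)phenyl]prop-2-yn-1-yl acetate | C#CC(OC(C)=O)c1ccc(OCc2ccccc2)c(OCc2ccccc2)c1 | intermediate
10 | 5-(benzyloxy)-3-{[(1S)-1-[3,4-bis(benzyloxy)phenyl]prop-2-yn-1-yl]oxy}-2-vinylphenyl 3,4,5-tris(benzyloxy)benzoate | C=Cc1c(OC(=O)c2cc(OCc3ccccc3)c(OCc3ccccc3)c(OCc3ccccc3)c2)cc(OCc2ccccc2)cc1O[C@H](c1ccc(OCc2ccccc2)c(OCc2ccccc2)c1)C#C | intermediate
11 | (3R)-3-[3,4-bis(benzyloxy)phenyl]-3-[5-(benzyloxy)-3-{[3,4,5-tris(benzyloxy)benzoyl]oxy}-2-vinylphenoxy]prop-1-en-2-yl 3,4,5-tris(benzyloxy)benzoate | C=Cc1c(OC(=O)c2cc(OCc3ccccc3)c(OCc3ccccc3)c(OCc3ccccc3)c2)cc(OCc2ccccc2)cc1O[C@H](c1ccc(OCc2ccccc2)c(OCc2ccccc2)c1)C(=C)OC(=O)c1cc(OCc2ccccc2)c(OCc2ccccc2)c(OCc2ccccc2)c1 | intermediate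
12 | (2R)-7-(benzyloxy)-2-[3,4-bis(benzyloxy)phenyl]-2H-chromene-3,5-diyl bis[3,4,5-tris(benzyloxy)benzoate] | O=C(Oc1cc(OCc2ccccc2)cc2c1C=C(OC(=O)c1cc(OCc3ccccc3)c(OCc3ccccc3)c(OCc3ccccc3)c1)[C@@H](c1ccc(OCc3ccccc3)c(OCc3ccccc3)c1)O2)c1cc(OCc2ccccc2)c(OCc2ccccc2)c(OCc2ccccc2)c1 | intermediate
13 | (2R,3R)-7-(benzyloxy)-2-[3,4-bis(benzyloxy)phenyl]-3,4-dihydro-2H-chromene-3,5-diyl bis[3,4,5-tris(benzyloxy)benzoate] | O=C(Oc1cc(OCc2ccccc2)cc2c1C[C@@H](OC(=O)c1cc(OCc3ccccc3)c(OCc3ccccc3)c(OCc3ccccc3)c1)[C@@H](c1ccc(OCc3ccccc3)c(OCc3ccccc3)c1)O2)c1cc(OCc2ccccc2)c(OCc2ccccc2)c(OCc2ccccc2)c1 | intermediate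
14 | (−)-epicatechin 3,5-di-O-gallate, (2R,3R)-2-(3,4-dihydroxyphenyl)-7-hydroxy-3,4-dihydro-2H-chromene-3,5-diyl bis(3,4,5-trihydroxybenzoate) | O=C(Oc1cc(O)cc2c1C[C@@H](OC(=O)c1cc(O)c(O)c(O)c1)[C@@H](c1ccc(O)c(O)c1)O2)c1cc(O)c(O)c(O)c1 | target

**Step count**
- Total steps: 9.
- Longest linear sequence: 8 steps, from 1 to 14 through steps 1, 2, 3, 5, 6, 7, 8 and 9.

**Steps most likely to fail**

**Step 7 (ring-closing metathesis).**
- *Risk:* the substrate-derived alkylidene may rest as its O1 chelate. It may also be used up by styrene homodimerisation and catalyst decay before the crowded, carbonyl-flanked 1,1-disubstituted alkene is engaged.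
- *Fallback:* the C3=C4 metathesis is kept, but the group on C3 is changed and the gallate is brought in after ring closure. The fallback sets out from alkyne 10. An NHC–copper-catalysed α-selective protoboration (N-aryl NHC–CuCl, NaOtBu cat., B2pin2, MeOH, THF, low temperature) favours the internal boronate with propargylic ethers. It should give the (S)-2-(pinacolboryl)allyl aryl ether F1. Ring-closing metathesis of such 1,1-disubstituted alkenyl boronates with a terminal alkene is established and should give the (2S)-3-(pinacolboryl)flav-3-ene F2. A copper-mediated oxidative C–O coupling of the alkenyl boronate with acid 4 (Chan–Lam type enol ester synthesis; Cu(I) salt, DMAP, O2, 4 Å sieves) then comes back to the route at 12.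

**Step 5 (propargylic etherification).**
- *Risk:* carbon attack by the electron-rich ring A may compete with oxygen attack. Uncatalysed ionisation of the electron-rich propargylic acetate may erode the enantiomeric purity. Base-induced acyl transfer between phenols may scramble the monogallate.
- *Fallback:* creation of the stereocentre is separated from formation of the C–O bond. The fallback sets out from racemic acetate 9. Lipase-catalysed butanolysis (immobilised Candida antarctica lipase B, n-BuOH, MTBE) should release the fast-reacting enantiomer as (R)-1-[3,4-bis(benzyloxy)phenyl]prop-2-yn-1-ol F3. It should leave behind (S)-1-[3,4-bis(benzyloxy)phenyl]prop-2-yn-1-yl acetate F4. Mitsunobu etherification of the alcohol with phenol 5 (PPh3, DIAD, toluene, −20 °C, a non-polar medium chosen to hold back ionisation) proceeds with inversion and comes back to the route at 10.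

**Step 8 (hydrogenation of the enol gallate).**
- *Risk:* facial selectivity may be poor. Hydrogenolysis of the allylic and benzylic O1–C2 bond or of the vinylic C3–O bond may precede saturation of the alkene.
- *Fallback:* C3 is set by hydride addition to a ketone, not by alkene hydrogenation. The fallback sets out from 12. A neutral, distannoxane-catalysed transfer of the enol gallate acyl group to methanol uses the fact that enol esters are irreversible acyl donors. It should unmask the (2R)-flavan-3-one 5-gallate F5 without a base that could epimerise C2. L-Selectride (THF, −78 °C) attacks the ketone on the face away from the C2 aryl group. This is the established way from flavan-3-ones to 2,3-cis-flavan-3-ols, and it should give the (2R,3R)-flavan-3-ol 5-gallate F6. Steglich esterification with acid 4 comes back to the route at 13.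

**Further compounds**
F1 | step 7 | 5-(benzyloxy)-3-{[(1S)-1-[3,4-bis(benzyloxy)phenyl]-2-(4,4,5,5-tetramethyl-1,3,2-dioxaborolan-2-yl)prop-2-en-1-yl]oxy}-2-vinylphenyl 3,4,5-tris(benzyloxy)benzoate | C=Cc1c(OC(=O)c2cc(OCc3ccccc3)c(OCc3ccccc3)c(OCc3ccccc3)c2)cc(OCc2ccccc2)cc1O[C@H](c1ccc(OCc2ccccc2)c(OCc2ccccc2)c1)C(=C)B1OC(C)(C)C(C)(C)O1
F2 | step 7 | (2S)-7-(benzyloxy)-2-[3,4-bis(benzyloxy)phenyl]-3-(4,4,5,5-tetramethyl-1,3,2-dioxaborolan-2-yl)-2H-chromen-5-yl 3,4,5-tris(benzyloxy)benzoate | O=C(Oc1cc(OCc2ccccc2)cc2c1C=C(B1OC(C)(C)C(C)(C)O1)[C@@H](c1ccc(OCc3ccccc3)c(OCc3ccccc3)c1)O2)c1cc(OCc2ccccc2)c(OCc2ccccc2)c(OCc2ccccc2)c1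
F3 | step 5 | (R)-1-[3,4-bis(benzyloxy)phenyl]prop-2-yn-1-ol | O[C@@H](c1ccc(OCc2ccccc2)c(OCc2ccccc2)c1)C#C
F4 | step 5 | (S)-1-[3,4-bis(benzyloxy)phenyl]prop-2-yn-1-yl acetate | CC(=O)O[C@H](c1ccc(OCc2ccccc2)c(OCc2ccccc2)c1)C#C
F5 | step 8 | (2R)-7-(benzyloxy)-2-[3,4-bis(benzyloxy)phenyl]-3-oxo-3,4-dihydro-2H-chromen-5-yl 3,4,5-tris(benzyloxy)benzoate | O=C(Oc1cc(OCc2ccccc2)cc2c1CC(=O)[C@@H](c1ccc(OCc3ccccc3)c(OCc3ccccc3)c1)O2)c1cc(OCc2ccccc2)c(OCc2ccccc2)c(OCc2ccccc2)c1
F6 | step 8 | (2R,3R)-7-(benzyloxy)-2-[3,4-bis(benzyloxy)phenyl]-3-hydroxy-3,4-dihydro-2H-chromen-5-yl 3,4,5-tris(benzyloxy)benzoate | O=C(Oc1cc(OCc2ccccc2)cc2c1C[C@@H](O)[C@@H](c1ccc(OCc3ccccc3)c(OCc3ccccc3)c1)O2)c1cc(OCc2ccccc2)c(OCc2ccccc2)c(OCc2ccccc2)c1
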